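**Retrosynthetic overview**
1. Target ⇒ (allylic oxidation, desilylation) bis-TBS anhydride 28 ⇒ CO + β-lactone 26. The strategy rests on this feature: the oxolane-2,5-dione ring C18–C19–C20(=O)–O–C21(=O) is the oxetan-2-one ring C18–C19–O–C21(=O) with one carbonyl, C20, inserted into the C19–O bond (C17 = carbinol, C18 = ring CH, C19 = ring CH2).
2. 26 ⇒ (Mitsunobu closure at C19) 2-(hydroxymethyl)-3-silyloxy acid 25 ⇒ (auxiliary and PMB removal) imide 22.
3. C14=C15 ⇒ Wittig reaction of C15 aldehyde 10 with α-formyl ylide 19 (from farnesyl bromide and tert-butyl acetate, C12–C13 bond), then Luche reduction and silylation of C22–OH.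
4. C17–C18 with both stereocentres ⇒ Evans syn aldol of the 3-(PMB-oxy)propanoyl imide 4 with 3-(TBS-oxy)propanal 5.
5. Ring order: the target has one ring; the four-membered lactone is closed first (step 16) and then expanded to the five-membered anhydride (step 17).

Key step: step 17

Remark: atom numbers follow the terpenoid chain (C1–C19, anhydride carbonyls C20 on C19 and C21 on C18, C22 = the carbon on C14); TBS = tert-butyldimethylsilyl, PMB = 4-methoxybenzyl; acid 1 and aldehyde 5 are taken as catalogue chemicals, and the free β-hydroxy anhydride is assumed to be isolable because it is the target itself.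

**Route**

Step 1
Reactants: 1 3-[(4-methoxybenzyl)oxy]propanoic acid; 2 (S)-4-benzyloxazolidin-2-one
Product: 4 (S)-4-benzyl-3-{3-[(4-methoxybenzyl)oxy]propanoyl}oxazolidin-2-one, via mixed pivalic anhydride 3 (not isolated)
Conditions: PivCl, Et3N, THF, −20 °C; then 2, LiCl, −20 °C to rt
Reagents that add atoms: none
Why: N-acylation of the oxazolidinone through the mixed pivalic anhydride is a standard preparation of Evans imides, and the PMB ether is inert to it.

Step 2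
Reactants: 4 (S)-4-benzyl-3-{3-[(4-methoxybenzyl)oxy]propanoyl}oxazolidin-2-one; 5 3-[(tert-butyldimethylsilyl)oxy]propanal
Product: 7 (S)-4-benzyl-3-[(2S,3R)-5-(TBS-oxy)-3-hydroxy-2-(PMB-oxymethyl)pentanoyl]oxazolidin-2-one, via (Z)-dibutylboron enolate 6 (not isolated)
Conditions: Bu2BOTf, i-Pr2NEt, CH2Cl2, −78 to 0 °C; then 5, −78 to 0 °C; pH 7 buffer, MeOH, H2O2, 0 °C
Reagents that add atoms: none
Why: Evans syn aldol, in which the (Z)-boron enolate reacts through a closed Zimmerman–Traxler chair on the face away from the benzyl group, so that C18 (S) and C17 (R) are set together in the syn relation the lactone needs, while the covalent boron enolate should not expel the β-alkoxide.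

Step 3
Reactants: 7 (S)-4-benzyl-3-[(2S,3R)-5-(TBS-oxy)-3-hydroxy-2-(PMB-oxymethyl)pentanoyl]oxazolidin-2-one
Product: 8 (S)-4-benzyl-3-[(2S,3R)-3,5-bis(TBS-oxy)-2-(PMB-oxymethyl)pentanoyl]oxazolidin-2-one
Conditions: TBSOTf, 2,6-lutidine, CH2Cl2, −78 to 0 °C
Reagents that add atoms: tert-butyldimethylsilyl triflate, CC(C)(C)[Si](C)(C)OS(=O)(=O)C(F)(F)F
Why: Silylation of the hindered secondary aldol hydroxyl with the silyl triflate and a hindered base is routine and blocks retro-aldol cleavage in the later steps.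

Step 4
Reactants: 8 (S)-4-benzyl-3-[(2S,3R)-3,5-bis(TBS-oxy)-2-(PMB-oxymethyl)pentanoyl]oxazolidin-2-one
Product: 9 (S)-4-benzyl-3-[(2S,3R)-3-(TBS-oxy)-5-hydroxy-2-(PMB-oxymethyl)pentanoyl]oxazolidin-2-one
Conditions: HF·pyridine, pyridine, THF, 0 °C
Reagents that add atoms: none
Why: Selective desilylation of a primary TBS ether beside a hindered secondary one with buffered HF·pyridine is well established, and the α-branched imide carbonyl is shielded enough that the freed C15 hydroxyl should not lactonise if the crude alcohol is oxidised at once.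

Step 5
Reactants: 9 (S)-4-benzyl-3-[(2S,3R)-3-(TBS-oxy)-5-hydroxy-2-(PMB-oxymethyl)pentanoyl]oxazolidin-2-one
Product: 10 (S)-4-benzyl-3-[(2S,3R)-3-(TBS-oxy)-2-(PMB-oxymethyl)-5-oxopentanoyl]oxazolidin-2-one
Conditions: Dess–Martin periodinane, CH2Cl2, 0 °C to rt
Reagents that add atoms: none
Why: Dess–Martin oxidation should give the β-silyloxy aldehyde under near-neutral conditions without β-elimination or epimerisation at C18.

Step 6
Reactants: 11 (2E,6E)-farnesyl bromide; 12 tert-butyl acetate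
Product: 14 tert-butyl (4E,8E)-5,9,13-trimethyltetradeca-4,8,12-trienoate, via lithium enolate of tert-butyl acetate 13 (not isolated)
Conditions: LDA, THF, −78 °C; then 11, DMPU, −78 to 0 °C
Reagents that add atoms: none
Why: SN2 alkylation of the lithium ester enolate at the primary allylic bromide forms the C12–C13 bond and keeps the (E,E) geometry of the farnesyl unit.

Step 7
Reactants: 14 tert-butyl (4E,8E)-5,9,13-trimethyltetradeca-4,8,12-trienoate
Product: 15 (4E,8E)-5,9,13-trimethyltetradeca-4,8,12-trien-1-ol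
Conditions: LiAlH4, Et2O, 0 °C
Reagents that add atoms: none
Why: Hydride reduction of the ester to the primary alcohol (C14–OH) leaves the isolated trisubstituted alkenes untouched.

Step 8
Reactants: 15 (4E,8E)-5,9,13-trimethyltetradeca-4,8,12-trien-1-ol
Product: 16 (6E,10E)-14-iodo-2,6,10-trimethyltetradeca-2,6,10-triene
Conditions: I2, PPh3, imidazole, CH2Cl2, 0 °C to rt
Reagents that add atoms: iodine, II
Why: Appel-type iodination converts the primary alcohol into the iodide by SN2 displacement of the oxyphosphonium without affecting the alkenes.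

Step 9
Reactants: 16 (6E,10E)-14-iodo-2,6,10-trimethyltetradeca-2,6,10-triene
Product: 17 [(4E,8E)-5,9,13-trimethyltetradeca-4,8,12-trien-1-yl]triphenylphosphonium iodide
Conditions: PPh3, MeCN, reflux
Reagents that add atoms: triphenylphosphine, c1ccc(cc1)P(c1ccccc1)c1ccccc1
Why: Quaternisation of triphenylphosphine by the unhindered primary iodide (SN2) should give the phosphonium salt cleanly.

Step 10
Reactants: 17 [(4E,8E)-5,9,13-trimethyltetradeca-4,8,12-trien-1-yl]triphenylphosphonium iodide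
Product: 19 (5E,9E)-6,10,14-trimethyl-2-(triphenyl-λ5-phosphanylidene)pentadeca-5,9,13-trienal, via non-stabilised alkylidene ylide 18 (not isolated)
Conditions: t-BuOK, THF, 0 °C to rt; then HCO2Et, rt
Reagents that add atoms: ethyl formate, CCOC=O
Why: C-formylation of a non-stabilised ylide with ethyl formate (acyl substitution, then loss of the now acidic α-proton) is the known preparation of 2-(triphenylphosphoranylidene)alkanals and installs C22 at the aldehyde level on C14.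

Step 11
Reactants: 10 (S)-4-benzyl-3-[(2S,3R)-3-(TBS-oxy)-2-(PMB-oxymethyl)-5-oxopentanoyl]oxazolidin-2-one; 19 (5E,9E)-6,10,14-trimethyl-2-(triphenyl-λ5-phosphanylidene)pentadeca-5,9,13-trienal
Product: 20 (S)-4-benzyl-3-[(2S,3R,5E,9E,13E)-3-(TBS-oxy)-6-formyl-2-(PMB-oxymethyl)-10,14,18-trimethylnonadeca-5,9,13,17-tetraenoyl]oxazolidin-2-one
Conditions: toluene, 90 °C
Reagents that add atoms: none
Why: Wittig olefination with a formyl-stabilised α-alkyl ylide should give the (E)-2-alkyl enal (CHO trans to C16) under thermodynamic control, and the neutral ylide leaves the imide, the silyl ether and the C18 centre alone.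

Step 12
Reactants: 20 (S)-4-benzyl-3-[(2S,3R,5E,9E,13E)-3-(TBS-oxy)-6-formyl-2-(PMB-oxymethyl)-10,14,18-trimethylnonadeca-5,9,13,17-tetraenoyl]oxazolidin-2-one
Product: 21 (S)-4-benzyl-3-[(2S,3R,5E,9E,13E)-3-(TBS-oxy)-6-(hydroxymethyl)-2-(PMB-oxymethyl)-10,14,18-trimethylnonadeca-5,9,13,17-tetraenoyl]oxazolidin-2-one
Conditions: NaBH4, CeCl3·7H2O, MeOH/THF, −78 °C
Reagents that add atoms: none
Why: Luche 1,2-reduction of the enal at low temperature is much faster than borohydride attack on the N-acyloxazolidinone and keeps the C14=C15 geometry.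

Step 13
Reactants: 21 (S)-4-benzyl-3-[(2S,3R,5E,9E,13E)-3-(TBS-oxy)-6-(hydroxymethyl)-2-(PMB-oxymethyl)-10,14,18-trimethylnonadeca-5,9,13,17-tetraenoyl]oxazolidin-2-one
Product: 22 (S)-4-benzyl-3-[(2S,3R,5E,9E,13E)-3-(TBS-oxy)-6-(TBS-oxymethyl)-2-(PMB-oxymethyl)-10,14,18-trimethylnonadeca-5,9,13,17-tetraenoyl]oxazolidin-2-one
Conditions: TBSCl, imidazole, CH2Cl2, 0 °C to rt
Reagents that add atoms: tert-butyldimethylsilyl chloride, CC(C)(C)[Si](C)(C)Cl
Why: Standard silylation of the primary allylic alcohol masks C22–OH so that no free hydroxyl meets the Lewis acid or the anhydride in the key step.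

Step 14
Reactants: 22 (S)-4-benzyl-3-[(2S,3R,5E,9E,13E)-3-(TBS-oxy)-6-(TBS-oxymethyl)-2-(PMB-oxymethyl)-10,14,18-trimethylnonadeca-5,9,13,17-tetraenoyl]oxazolidin-2-one
Product: 23 (S)-4-benzyl-3-[(2S,3R,5E,9E,13E)-3-(TBS-oxy)-6-(TBS-oxymethyl)-2-(hydroxymethyl)-10,14,18-trimethylnonadeca-5,9,13,17-tetraenoyl]oxazolidin-2-one
Conditions: DDQ, CH2Cl2/pH 7 buffer, 0 °C
Reagents that add atoms: none
Why: Oxidative PMB cleavage with DDQ in wet dichloromethane frees only the C19 hydroxyl, and it is run before the acid is unveiled so that no carboxyl group can trap the benzylic cation.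

Step 15
Reactants: 23 (S)-4-benzyl-3-[(2S,3R,5E,9E,13E)-3-(TBS-oxy)-6-(TBS-oxymethyl)-2-(hydroxymethyl)-10,14,18-trimethylnonadeca-5,9,13,17-tetraenoyl]oxazolidin-2-one
Product: 25 (2S,3R,5E,9E,13E)-3-(TBS-oxy)-6-(TBS-oxymethyl)-2-(hydroxymethyl)-10,14,18-trimethylnonadeca-5,9,13,17-tetraenoic acid, via peroxy acid 24 (not isolated)
Conditions: LiOH, H2O2, THF/H2O, 0 °C; Na2SO3; then 1 M HCl to pH 3
Reagents that add atoms: hydrogen peroxide, OO
Why: Lithium hydroperoxide attacks the exocyclic imide carbonyl selectively (Evans auxiliary cleavage) and is too weakly basic to epimerise C18 or to cause retro-aldol loss of C19, and sulfite then reduces the peroxy acid to the acid.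

Step 16
Reactants: 25 (2S,3R,5E,9E,13E)-3-(TBS-oxy)-6-(TBS-oxymethyl)-2-(hydroxymethyl)-10,14,18-trimethylnonadeca-5,9,13,17-tetraenoic acid
Product: 26 (3S)-3-[(1R,3E,7E,11E)-1-(TBS-oxy)-4-(TBS-oxymethyl)-8,12,16-trimethylheptadeca-3,7,11,15-tetraen-1-yl]oxetan-2-one
Conditions: PPh3, DIAD, THF, −78 to 0 °C
Reagents that add atoms: none
Why: Mitsunobu lactonisation by hydroxyl activation, in which the carboxylate displaces the primary oxyphosphonium at C19 (4-exo-tet) as in the known closure of 2-substituted 3-hydroxypropanoic acids to α-substituted β-propiolactones, with C18 not a reacting centre.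

Step 17
Reactants: 26 (3S)-3-[(1R,3E,7E,11E)-1-(TBS-oxy)-4-(TBS-oxymethyl)-8,12,16-trimethylheptadeca-3,7,11,15-tetraen-1-yl]oxetan-2-one; 27 carbon monoxide
Product: 28 (3S)-3-[(1R,3E,7E,11E)-1-(TBS-oxy)-4-(TBS-oxymethyl)-8,12,16-trimethylheptadeca-3,7,11,15-tetraen-1-yl]oxolane-2,5-dione
Conditions: [(salph)Al(THF)2][Co(CO)4] (5 mol %), CO (14 bar), toluene, 50 °C
Reagents that add atoms: none
Why: The aluminium cation binds the lactone carbonyl and tetracarbonylcobaltate opens the ring by SN2 attack at the unsubstituted C19, giving an aluminium carboxylate (C21) and a C19–cobalt alkyl. Migratory insertion of CO forms the C19–C20 bond, and the carboxylate oxygen then attacks the acylcobalt (5-exo-trig acyl substitution) to form the C20–O bond, close the oxolane-2,5-dione ring and release the cobaltate. The closest known reaction is the Lewis acid/cobaltate-catalysed ring-expansion carbonylation of β-lactones to succinic anhydrides. No stereocentre is created: C19 is a CH2 group, and C18 and C17 are not touched, so the configuration from the aldol step is carried through. The step needs cleavage of the alkyl C19–O bond and not the acyl C21–O bond, which the soft cobaltate attacking a primary ring carbon should secure. It also needs no epimerisation at C18 and no acylation of hydroxyl groups by the product, which the neutral aprotic medium and the two silyl ethers should secure, with the trisubstituted alkenes inert in the absence of hydrogen.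

Step 18
Reactants: 28 (3S)-3-[(1R,3E,7E,11E)-1-(TBS-oxy)-4-(TBS-oxymethyl)-8,12,16-trimethylheptadeca-3,7,11,15-tetraen-1-yl]oxolane-2,5-dione
Product: 29 (3S)-3-[(1R,3E,7E,11E)-1-hydroxy-4-(hydroxymethyl)-8,12,16-trimethylheptadeca-3,7,11,15-tetraen-1-yl]oxolane-2,5-dione
Conditions: HF·pyridine, THF, 0 °C to rt; filtration through a short silica plug, no aqueous base
Reagents that add atoms: none
Why: Fluoride cleavage of both silyl ethers in an acidic non-aqueous medium should leave the anhydride closed, because neither hydroxide nor alkoxide is present and the work-up avoids base.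

Step 19
Reactants: 29 (3S)-3-[(1R,3E,7E,11E)-1-hydroxy-4-(hydroxymethyl)-8,12,16-trimethylheptadeca-3,7,11,15-tetraen-1-yl]oxolane-2,5-dione
Product: 30 (3S)-3-[(1R,3E,7E,11E)-4-formyl-1-hydroxy-8,12,16-trimethylheptadeca-3,7,11,15-tetraen-1-yl]oxolane-2,5-dione
Conditions: activated MnO2, CH2Cl2, rt
Reagents that add atoms: none
Why: Manganese dioxide oxidises only the primary allylic alcohol and leaves the saturated secondary C17 hydroxyl and the anhydride, so the (E)-enal should form without isomerisation.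

**Compound list**
1 | 3-[(4-methoxybenzyl)oxy]propanoic acid | COc1ccc(COCCC(=O)O)cc1 | starting material
2 | (S)-4-benzyloxazolidin-2-one | O=C1N[C@@H](Cc2ccccc2)CO1 | starting material
3 | mixed anhydride of 1 with pivalic acid | COc1ccc(COCCC(=O)OC(=O)C(C)(C)C)cc1 | intermediate (not isolated)
4 | (S)-4-benzyl-3-{3-[(4-methoxybenzyl)oxy]propanoyl}oxazolidin-2-one | COc1ccc(COCCC(=O)N2[C@@H](Cc3ccccc3)COC2=O)cc1 | intermediate
5 | 3-[(tert-butyldimethylsilyl)oxy]propanal | CC(C)(C)[Si](C)(C)OCCC=O | starting material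
6 | (Z)-dibutylboron enolate of 4 | CCCCB(CCCC)O/C(=C\COCc1ccc(OC)cc1)N1[C@@H](Cc2ccccc2)COC1=O | intermediate (not isolated)
7 | (S)-4-benzyl-3-[(2S,3R)-5-(TBS-oxy)-3-hydroxy-2-(PMB-oxymethyl)pentanoyl]oxazolidin-2-one | CC(C)(C)[Si](C)(C)OCC[C@@H](O)[C@H](COCc1ccc(OC)cc1)C(=O)N1[C@@H](Cc2ccccc2)COC1=O | intermediate
8 | (S)-4-benzyl-3-[(2S,3R)-3,5-bis(TBS-oxy)-2-(PMB-oxymethyl)pentanoyl]oxazolidin-2-one | CC(C)(C)[Si](C)(C)OCC[C@@H](O[Si](C)(C)C(C)(C)C)[C@H](COCc1ccc(OC)cc1)C(=O)N1[C@@H](Cc2ccccc2)COC1=O | intermediate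
9 | (S)-4-benzyl-3-[(2S,3R)-3-(TBS-oxy)-5-hydroxy-2-(PMB-oxymethyl)pentanoyl]oxazolidin-2-one | OCC[C@@H](O[Si](C)(C)C(C)(C)C)[C@H](COCc1ccc(OC)cc1)C(=O)N1[C@@H](Cc2ccccc2)COC1=O | intermediate
10 | (S)-4-benzyl-3-[(2S,3R)-3-(TBS-oxy)-2-(PMB-oxymethyl)-5-oxopentanoyl]oxazolidin-2-one | O=CC[C@@H](O[Si](C)(C)C(C)(C)C)[C@H](COCc1ccc(OC)cc1)C(=O)N1[C@@H](Cc2ccccc2)COC1=O | intermediate
11 | (2E,6E)-farnesyl bromide | CC(C)=CCC/C(C)=C/CC/C(C)=C/CBr | starting material
12 | tert-butyl acetate | CC(=O)OC(C)(C)C | starting material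
13 | lithium enolate of tert-butyl acetate | [Li+].C=C([O-])OC(C)(C)C | intermediate (not isolated)
14 | tert-butyl (4E,8E)-5,9,13-trimethyltetradeca-4,8,12-trienoate | CC(C)=CCC/C(C)=C/CC/C(C)=C/CCC(=O)OC(C)(C)C | intermediate
15 | (4E,8E)-5,9,13-trimethyltetradeca-4,8,12-trien-1-ol | CC(C)=CCC/C(C)=C/CC/C(C)=C/CCCO | intermediate
16 | (6E,10E)-14-iodo-2,6,10-trimethyltetradeca-2,6,10-triene | CC(C)=CCC/C(C)=C/CC/C(C)=C/CCCI | intermediate
17 | [(4E,8E)-5,9,13-trimethyltetradeca-4,8,12-trien-1-yl]triphenylphosphonium iodide | CC(C)=CCC/C(C)=C/CC/C(C)=C/CCC[P+](c1ccccc1)(c1ccccc1)c1ccccc1.[I-] | intermediate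
18 | [(4E,8E)-5,9,13-trimethyltetradeca-4,8,12-trienylidene]triphenylphosphorane | CC(C)=CCC/C(C)=C/CC/C(C)=C/CCC=P(c1ccccc1)(c1ccccc1)c1ccccc1 | intermediate (not isolated)
19 | (5E,9E)-6,10,14-trimethyl-2-(triphenyl-λ5-phosphanylidene)pentadeca-5,9,13-trienal | CC(C)=CCC/C(C)=C/CC/C(C)=C/CCC(C=O)=P(c1ccccc1)(c1ccccc1)c1ccccc1 | intermediate
20 | (S)-4-benzyl-3-[(2S,3R,5E,9E,13E)-3-(TBS-oxy)-6-formyl-2-(PMB-oxymethyl)-10,14,18-trimethylnonadeca-5,9,13,17-tetraenoyl]oxazolidin-2-one | CC(C)=CCC/C(C)=C/CC/C(C)=C/CC/C(C=O)=C\C[C@@H](O[Si](C)(C)C(C)(C)C)[C@H](COCc1ccc(OC)cc1)C(=O)N1[C@@H](Cc2ccccc2)COC1=O | intermediate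
21 | (S)-4-benzyl-3-[(2S,3R,5E,9E,13E)-3-(TBS-oxy)-6-(hydroxymethyl)-2-(PMB-oxymethyl)-10,14,18-trimethylnonadeca-5,9,13,17-tetraenoyl]oxazolidin-2-one | CC(C)=CCC/C(C)=C/CC/C(C)=C/CC/C(CO)=C\C[C@@H](O[Si](C)(C)C(C)(C)C)[C@H](COCc1ccc(OC)cc1)C(=O)N1[C@@H](Cc2ccccc2)COC1=O | intermediate
22 | (S)-4-benzyl-3-[(2S,3R,5E,9E,13E)-3-(TBS-oxy)-6-(TBS-oxymethyl)-2-(PMB-oxymethyl)-10,14,18-trimethylnonadeca-5,9,13,17-tetraenoyl]oxazolidin-2-one | CC(C)=CCC/C(C)=C/CC/C(C)=C/CC/C(CO[Si](C)(C)C(C)(C)C)=C\C[C@@H](O[Si](C)(C)C(C)(C)C)[C@H](COCc1ccc(OC)cc1)C(=O)N1[C@@H](Cc2ccccc2)COC1=O | intermediate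
23 | (S)-4-benzyl-3-[(2S,3R,5E,9E,13E)-3-(TBS-oxy)-6-(TBS-oxymethyl)-2-(hydroxymethyl)-10,14,18-trimethylnonadeca-5,9,13,17-tetraenoyl]oxazolidin-2-one | CC(C)=CCC/C(C)=C/CC/C(C)=C/CC/C(CO[Si](C)(C)C(C)(C)C)=C\C[C@@H](O[Si](C)(C)C(C)(C)C)[C@H](CO)C(=O)N1[C@@H](Cc2ccccc2)COC1=O | intermediate
24 | (2S,3R,5E,9E,13E)-3-(TBS-oxy)-6-(TBS-oxymethyl)-2-(hydroxymethyl)-10,14,18-trimethylnonadeca-5,9,13,17-tetraeneperoxoic acid | CC(C)=CCC/C(C)=C/CC/C(C)=C/CC/C(CO[Si](C)(C)C(C)(C)C)=C\C[C@@H](O[Si](C)(C)C(C)(C)C)[C@H](CO)C(=O)OO | intermediate (not isolated)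
25 | (2S,3R,5E,9E,13E)-3-(TBS-oxy)-6-(TBS-oxymethyl)-2-(hydroxymethyl)-10,14,18-trimethylnonadeca-5,9,13,17-tetraenoic acid | CC(C)=CCC/C(C)=C/CC/C(C)=C/CC/C(CO[Si](C)(C)C(C)(C)C)=C\C[C@@H](O[Si](C)(C)C(C)(C)C)[C@H](CO)C(=O)O | intermediate
26 | (3S)-3-[(1R,3E,7E,11E)-1-(TBS-oxy)-4-(TBS-oxymethyl)-8,12,16-trimethylheptadeca-3,7,11,15-tetraen-1-yl]oxetan-2-one | CC(C)=CCC/C(C)=C/CC/C(C)=C/CC/C(CO[Si](C)(C)C(C)(C)C)=C\C[C@@H](O[Si](C)(C)C(C)(C)C)[C@@H]1COC1=O | intermediate
27 | carbon monoxide | [C-]#[O+] | starting material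
28 | (3S)-3-[(1R,3E,7E,11E)-1-(TBS-oxy)-4-(TBS-oxymethyl)-8,12,16-trimethylheptadeca-3,7,11,15-tetraen-1-yl]oxolane-2,5-dione | CC(C)=CCC/C(C)=C/CC/C(C)=C/CC/C(CO[Si](C)(C)C(C)(C)C)=C\C[C@@H](O[Si](C)(C)C(C)(C)C)[C@@H]1CC(=O)OC1=O | intermediate
29 | (3S)-3-[(1R,3E,7E,11E)-1-hydroxy-4-(hydroxymethyl)-8,12,16-trimethylheptadeca-3,7,11,15-tetraen-1-yl]oxolane-2,5-dione | CC(C)=CCC/C(C)=C/CC/C(C)=C/CC/C(CO)=C\C[C@@H](O)[C@@H]1CC(=O)OC1=O | intermediate
30 | (3S)-3-[(1R,3E,7E,11E)-4-formyl-1-hydroxy-8,12,16-trimethylheptadeca-3,7,11,15-tetraen-1-yl]oxolane-2,5-dione | CC(C)=CCC/C(C)=C/CC/C(C)=C/CC/C(C=O)=C\C[C@@H](O)[C@@H]1CC(=O)OC1=O | target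

**Step count**
Total: 19 steps. Longest linear sequence: 14 steps (steps 1–5 and 11–19; the ylide branch, steps 6–10 and 11–19, is equally long).

**Steps most likely to fail**

Step 17 (ring-expansion carbonylation). Attack of the cobaltate at C19, a primary carbon flanked by the branched C18, may be slower than Lewis-acid-induced β-elimination of the lactone to the 2-methylene acid or than deactivation of the catalyst, so that no CO is inserted. The fallback brings in C20 as part of a succinate and closes the anhydride by dehydration; it sets out from oxazolidinone 2 (with aldehyde 5 and ylide 19 as in the main route) and returns at anhydride 28. Oxazolidinone 2 is acylated with mono-tert-butyl succinate (PivCl, Et3N, LiCl) to the succinyl imide F1. Its dibutylboron enolate adds to aldehyde 5 to give the syn aldol F2, and TBSOTf gives the bis-silyl ether F3. Buffered HF·pyridine frees the primary alcohol F4, and Dess–Martin oxidation gives the aldehyde F5. Wittig reaction with ylide 19 gives the enal F6, Luche reduction the allylic alcohol F7, and TBSCl the silyl ether F8. LiOH/H2O2 removes the auxiliary to give the mono acid F9, TMSOTf/2,6-lutidine cleaves the tert-butyl ester to the diacid F10, and DCC in CH2Cl2 dehydrates this to 28. O17 stays silylated throughout, so the diacid cannot lactonise.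

Step 18 (global desilylation beside the anhydride). The hindered C17 silyl ether needs long exposure, during which the anhydride may open, or the freed C17 hydroxyl may transfer onto C20 in the pyridine-containing medium to give the γ-lactone acid. The fallback changes the protecting groups before the key step so that the last unmasking takes minutes; it sets out from β-lactone 26 and returns at diol 29. HF·pyridine at the lactone stage gives the diol lactone F11, and TESOTf/2,6-lutidine gives the bis-triethylsilyl lactone F12. The same carbonylation gives the bis-triethylsilyl anhydride F13, and brief treatment with dilute HF·pyridine in THF at −20 °C gives 29.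

Step 16 (closure of the four-membered lactone). The oxyphosphonium carboxylate may fragment by decarboxylative elimination to the 1,1-disubstituted alkene, or react intermolecularly, instead of closing the strained ring. The fallback activates the carboxyl group and not the hydroxyl group; it sets out from hydroxy acid 25 and returns at β-lactone 26. Benzenesulfonyl chloride in pyridine at 0 °C gives the mixed carboxylic sulfonic anhydride F14 (not isolated), which the C19 hydroxyl closes by acyl substitution (4-exo-trig).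

**Further compounds**
F1 | step 17 | (S)-4-benzyl-3-(4-tert-butoxy-4-oxobutanoyl)oxazolidin-2-one | CC(C)(C)OC(=O)CCC(=O)N1[C@@H](Cc2ccccc2)COC1=O
F2 | step 17 | tert-butyl (3S,4R)-3-[(S)-4-benzyl-2-oxooxazolidine-3-carbonyl]-6-(TBS-oxy)-4-hydroxyhexanoate | CC(C)(C)[Si](C)(C)OCC[C@@H](O)[C@H](CC(=O)OC(C)(C)C)C(=O)N1[C@@H](Cc2ccccc2)COC1=O
F3 | step 17 | tert-butyl (3S,4R)-3-[(S)-4-benzyl-2-oxooxazolidine-3-carbonyl]-4,6-bis(TBS-oxy)hexanoate | CC(C)(C)[Si](C)(C)OCC[C@@H](O[Si](C)(C)C(C)(C)C)[C@H](CC(=O)OC(C)(C)C)C(=O)N1[C@@H](Cc2ccccc2)COC1=O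
F4 | step 17 | tert-butyl (3S,4R)-3-[(S)-4-benzyl-2-oxooxazolidine-3-carbonyl]-4-(TBS-oxy)-6-hydroxyhexanoate | OCC[C@@H](O[Si](C)(C)C(C)(C)C)[C@H](CC(=O)OC(C)(C)C)C(=O)N1[C@@H](Cc2ccccc2)COC1=O
F5 | step 17 | tert-butyl (3S,4R)-3-[(S)-4-benzyl-2-oxooxazolidine-3-carbonyl]-4-(TBS-oxy)-6-oxohexanoate | O=CC[C@@H](O[Si](C)(C)C(C)(C)C)[C@H](CC(=O)OC(C)(C)C)C(=O)N1[C@@H](Cc2ccccc2)COC1=O
F6 | step 17 | tert-butyl (3S,4R,6E,10E,14E)-3-[(S)-4-benzyl-2-oxooxazolidine-3-carbonyl]-4-(TBS-oxy)-7-formyl-11,15,19-trimethylicosa-6,10,14,18-tetraenoate | CC(C)=CCC/C(C)=C/CC/C(C)=C/CC/C(C=O)=C\C[C@@H](O[Si](C)(C)C(C)(C)C)[C@H](CC(=O)OC(C)(C)C)C(=O)N1[C@@H](Cc2ccccc2)COC1=O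
F7 | step 17 | tert-butyl (3S,4R,6E,10E,14E)-3-[(S)-4-benzyl-2-oxooxazolidine-3-carbonyl]-4-(TBS-oxy)-7-(hydroxymethyl)-11,15,19-trimethylicosa-6,10,14,18-tetraenoate | CC(C)=CCC/C(C)=C/CC/C(C)=C/CC/C(CO)=C\C[C@@H](O[Si](C)(C)C(C)(C)C)[C@H](CC(=O)OC(C)(C)C)C(=O)N1[C@@H](Cc2ccccc2)COC1=O
F8 | step 17 | tert-butyl (3S,4R,6E,10E,14E)-3-[(S)-4-benzyl-2-oxooxazolidine-3-carbonyl]-4-(TBS-oxy)-7-(TBS-oxymethyl)-11,15,19-trimethylicosa-6,10,14,18-tetraenoate | CC(C)=CCC/C(C)=C/CC/C(C)=C/CC/C(CO[Si](C)(C)C(C)(C)C)=C\C[C@@H](O[Si](C)(C)C(C)(C)C)[C@H](CC(=O)OC(C)(C)C)C(=O)N1[C@@H](Cc2ccccc2)COC1=O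
F9 | step 17 | (2S)-2-[(1R,3E,7E,11E)-1-(TBS-oxy)-4-(TBS-oxymethyl)-8,12,16-trimethylheptadeca-3,7,11,15-tetraen-1-yl]butanedioic acid 4-tert-butyl ester | CC(C)=CCC/C(C)=C/CC/C(C)=C/CC/C(CO[Si](C)(C)C(C)(C)C)=C\C[C@@H](O[Si](C)(C)C(C)(C)C)[C@H](CC(=O)OC(C)(C)C)C(=O)O
F10 | step 17 | (2S)-2-[(1R,3E,7E,11E)-1-(TBS-oxy)-4-(TBS-oxymethyl)-8,12,16-trimethylheptadeca-3,7,11,15-tetraen-1-yl]butanedioic acid | CC(C)=CCC/C(C)=C/CC/C(C)=C/CC/C(CO[Si](C)(C)C(C)(C)C)=C\C[C@@H](O[Si](C)(C)C(C)(C)C)[C@H](CC(=O)O)C(=O)O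
F11 | step 18 | (3S)-3-[(1R,3E,7E,11E)-1-hydroxy-4-(hydroxymethyl)-8,12,16-trimethylheptadeca-3,7,11,15-tetraen-1-yl]oxetan-2-one | CC(C)=CCC/C(C)=C/CC/C(C)=C/CC/C(CO)=C\C[C@@H](O)[C@@H]1COC1=O
F12 | step 18 | (3S)-3-[(1R,3E,7E,11E)-1-(triethylsilyloxy)-4-(triethylsilyloxymethyl)-8,12,16-trimethylheptadeca-3,7,11,15-tetraen-1-yl]oxetan-2-one | CC(C)=CCC/C(C)=C/CC/C(C)=C/CC/C(CO[Si](CC)(CC)CC)=C\C[C@@H](O[Si](CC)(CC)CC)[C@@H]1COC1=O
F13 | step 18 | (3S)-3-[(1R,3E,7E,11E)-1-(triethylsilyloxy)-4-(triethylsilyloxymethyl)-8,12,16-trimethylheptadeca-3,7,11,15-tetraen-1-yl]oxolane-2,5-dione | CC(C)=CCC/C(C)=C/CC/C(C)=C/CC/C(CO[Si](CC)(CC)CC)=C\C[C@@H](O[Si](CC)(CC)CC)[C@@H]1CC(=O)OC1=O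
F14 | step 16 | mixed anhydride of acid 25 with benzenesulfonic acid | CC(C)=CCC/C(C)=C/CC/C(C)=C/CC/C(CO[Si](C)(C)C(C)(C)C)=C\C[C@@H](O[Si](C)(C)C(C)(C)C)[C@H](CO)C(=O)OS(=O)(=O)c1ccccc1
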